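**Retrosynthetic overview**

1. Feature: in the target the ester oxygen lies between C2 (the CH that carries the ring B CH2) and the carbonyl carbon of ring C. Without that oxygen the chain is a ring C aryl ketone whose C1(OH)–C2 pair is a syn-aldol.
2. Target 22 ⇐ removal of four silyl groups ⇐ 21 ⇐ prenyl–ring B bond by Stille coupling at a ring B bromide ⇐ ester 20.
3. 20 ⇐ Baeyer–Villiger insertion of oxygen into the C2–C(=O) bond of aryl ketone 19, C2 migrating with retention.
4. 19 ⇐ Weinreb amide 14 + ring C arylmagnesium bromide 17; 14 ⇐ Evans syn-aldol (C1–C2 bond, both stereocentres) of imide 7 (ring B) with aldehyde 9 (ring A).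
5. No ring is formed: rings B, A and C enter preformed, in that order, from 1, 8 and 15.

Key step: step 10

Remark: locants follow the propane chain (C1 = carbinol carbon on ring A, C2 = ester-bearing carbon, C3 = CH2 on ring B; ring C = the 4-hydroxy-3,5-dimethoxybenzoyl ring); the target is (1S,2R); TBS = tert-butyldimethylsilyl, TES = triethylsilyl; tributyl(3-methylbut-2-en-1-yl)stannane is taken as a purchasable reagent.

**Route**

Step 1
Reactants: 1 3-(4-hydroxyphenyl)propanoic acid
Product: 2 3-(3-bromo-4-hydroxyphenyl)propanoic acid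
Conditions: NBS (1.0 equiv), MeCN, −10 °C to rt
Reagents that add atoms: N-bromosuccinimide, O=C1CCC(=O)N1Br
Why: Electrophilic aromatic bromination, in which the free phenol directs ortho because its para position carries the side chain, and one equivalent of NBS at low temperature should stop at the monobromide.

Step 2
Reactants: 2 3-(3-bromo-4-hydroxyphenyl)propanoic acid
Product: 4 3-[3-bromo-4-(tert-butyldimethylsilyloxy)phenyl]propanoic acid, via bis-silyl derivative 3 (not isolated)
Conditions: TBSCl, imidazole, DMF, rt; then AcOH/THF/H2O, rt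
Reagents that add atoms: tert-butyldimethylsilyl chloride (TBSCl), CC(C)(C)[Si](C)(C)Cl
Why: Imidazole-promoted silylation of phenol and acid followed by selective hydrolysis of the far more labile silyl ester under mild aqueous acid, which an aryl silyl ether should tolerate.

Step 3
Reactants: 4 3-[3-bromo-4-(tert-butyldimethylsilyloxy)phenyl]propanoic acid; 5 (R)-4-benzyl-2-oxazolidinone
Product: 7 (R)-4-benzyl-3-{3-[3-bromo-4-(tert-butyldimethylsilyloxy)phenyl]propanoyl}oxazolidin-2-one, via mixed pivalic anhydride 6 (not isolated)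
Conditions: PivCl, Et3N, THF, −20 °C; then 5, LiCl, −20 °C to rt
Reagents that add atoms: none
Why: N-acylation of an oxazolidinone through a mixed pivalic anhydride, in which LiCl/Et3N activates the oxazolidinone N–H and the hindered pivaloyl carbonyl is not attacked, no stereocentre being touched.

Step 4
Reactants: 8 4-hydroxy-2-methoxybenzaldehyde
Product: 9 4-(tert-butyldimethylsilyloxy)-2-methoxybenzaldehyde
Conditions: TBSCl, imidazole, DMF, rt
Reagents that add atoms: tert-butyldimethylsilyl chloride (TBSCl), CC(C)(C)[Si](C)(C)Cl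
Why: Standard imidazole-promoted silyl ether formation, which removes the acidic phenol proton that would otherwise quench the boron enolate.

Step 5
Reactants: 7 (R)-4-benzyl-3-{3-[3-bromo-4-(tert-butyldimethylsilyloxy)phenyl]propanoyl}oxazolidin-2-one; 9 4-(tert-butyldimethylsilyloxy)-2-methoxybenzaldehyde
Product: 12 (R)-4-benzyl-3-{(2R,3R)-2-[3-bromo-4-(TBS-oxy)benzyl]-3-hydroxy-3-[2-methoxy-4-(TBS-oxy)phenyl]propanoyl}oxazolidin-2-one, via Z-boron enolate 10 (not isolated), via boron aldolate 11 (not isolated)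
Conditions: Bu2BOTf, i-Pr2NEt, CH2Cl2, 0 °C; then 9, −78 to 0 °C; then pH 7 buffer (NaH2PO4/Na2HPO4), MeOH, 30% H2O2, 0 °C
Reagents that add atoms: none
Why: Evans syn-aldol reaction, in which Bu2BOTf/i-Pr2NEt gives the Z-boron enolate that adds to the aldehyde through a closed chair (Zimmerman–Traxler) transition state with the imide dipoles opposed and the auxiliary benzyl group shielding one enolate face, so that the (R)-auxiliary should set C2 and C1 together as the (2R,3R) syn adduct.

Step 6
Reactants: 12 syn-aldol imide (as named in step 5)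
Product: 13 (2R,3R)-2-[3-bromo-4-(TBS-oxy)benzyl]-3-hydroxy-N-methoxy-3-[2-methoxy-4-(TBS-oxy)phenyl]-N-methylpropanamide
Conditions: Me(MeO)NH·HCl, AlMe3, CH2Cl2, −20 to 0 °C; aq. potassium sodium tartrate
Reagents that add atoms: N,O-dimethylhydroxylamine hydrochloride, CNOC.Cl
Why: Weinreb transamidation of an aldol imide by the aluminium amide made from AlMe3 and the amine salt, directed to the exocyclic carbonyl by the free β-hydroxyl as its aluminium alkoxide, which is why it is run before the C1 oxygen is silylated.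

Step 7
Reactants: 13 β-hydroxy Weinreb amide (as named in step 6)
Product: 14 (2R,3R)-2-[3-bromo-4-(TBS-oxy)benzyl]-N-methoxy-3-[2-methoxy-4-(TBS-oxy)phenyl]-N-methyl-3-(triethylsilyloxy)propanamide
Conditions: TESOTf, 2,6-lutidine, CH2Cl2, −78 to 0 °C
Reagents that add atoms: triethylsilyl trifluoromethanesulfonate (TESOTf), CC[Si](CC)(CC)OS(=O)(=O)C(F)(F)F
Why: Silyl ether formation with a silyl triflate and a hindered pyridine base, which should cover the hindered benzylic C1–OH without ionising it, triethylsilyl being chosen so that this ether leaves under the mildest fluoride conditions at the end.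

Step 8
Reactants: 15 4-bromo-2,6-dimethoxyphenol
Product: 16 (4-bromo-2,6-dimethoxyphenoxy)(tert-butyl)dimethylsilane
Conditions: TBSCl, imidazole, DMF, rt to 40 °C
Reagents that add atoms: tert-butyldimethylsilyl chloride (TBSCl), CC(C)(C)[Si](C)(C)Cl
Why: Imidazole-promoted silylation of the flanked phenol, needed so that the aryl bromide can be turned into a Grignard reagent.

Step 9
Reactants: 14 C1-O-TES Weinreb amide (as named in step 7); 16 (4-bromo-2,6-dimethoxyphenoxy)(tert-butyl)dimethylsilane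
Product: 19 (2R,3R)-2-[3-bromo-4-(TBS-oxy)benzyl]-1-[3,5-dimethoxy-4-(TBS-oxy)phenyl]-3-[2-methoxy-4-(TBS-oxy)phenyl]-3-(triethylsilyloxy)propan-1-one, via arylmagnesium bromide 17 (not isolated), via magnesium hemiaminal 18 (not isolated)
Conditions: 16, Mg, 1,2-dibromoethane (cat.), THF, 50 °C; then 14, THF, 0 °C to rt; aq. NH4Cl
Reagents that add atoms: none
Why: Weinreb ketone synthesis, in which magnesium inserts into the C–Br bond of 16 and the arylmagnesium bromide adds once to the N-methoxy-N-methylamide to give a chelated tetrahedral adduct that holds until work-up, so that no tertiary alcohol should form and the α-stereocentre should stay intact, an arylmagnesium rather than an aryllithium reagent being used so that the ring B bromide is not exchanged.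

Step 10
Reactants: 19 ring C aryl ketone (as named in step 9)
Product: 20 (1S,2R)-3-[3-bromo-4-(TBS-oxy)phenyl]-1-[2-methoxy-4-(TBS-oxy)phenyl]-1-(triethylsilyloxy)propan-2-yl 3,5-dimethoxy-4-(TBS-oxy)benzoate
Conditions: mCPBA (excess), NaHCO3, CH2Cl2, 0 °C to rt; aq. Na2S2O3
Reagents that add atoms: meta-chloroperbenzoic acid (mCPBA), OOC(=O)c1cccc(Cl)c1
Why: The peracid adds to the ketone carbonyl to give the tetrahedral Criegee adduct, and the substituent that lies antiperiplanar to the breaking O–O bond and best carries positive charge shifts from carbon to oxygen as 3-chlorobenzoate leaves. The closest known reaction type is the Baeyer–Villiger oxidation of aryl secondary-alkyl ketones (aryl cyclohexyl or aryl isopropyl ketones to secondary-alkyl benzoates), in which the branched alkyl group migrates. No ring closes; the step only forms the C2–O and O–C(acyl) bonds. No new stereocentre arises: C2 migrates with its bonding pair on the same face and so keeps its configuration, and C1 is untouched (its descriptor changes from R to S only because C2 gains CIP rank). The step needs migration of C2 rather than of ring C, which should be favoured because C2 is a branched secondary carbon while ring C is a poor migrating aryl group, its 4-silyloxy oxygen being forced out of the ring plane by the two flanking methoxy groups, which from their meta positions act only as inductive acceptors. It also needs chemoselectivity, secured by the absence of any alkene (the prenyl group is still a bromide) and by the NaHCO3 buffer, which keeps 3-chlorobenzoic acid from ionising the benzylic C1 silyl ether.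

Step 11
Reactants: 20 C2 ester with ring B bromide (as named in step 10)
Product: 21 (1S,2R)-1-[2-methoxy-4-(TBS-oxy)phenyl]-3-[3-(3-methylbut-2-en-1-yl)-4-(TBS-oxy)phenyl]-1-(triethylsilyloxy)propan-2-yl 3,5-dimethoxy-4-(TBS-oxy)benzoate
Conditions: tributyl(3-methylbut-2-en-1-yl)stannane, Pd(PPh3)4 (cat.), toluene, 100 °C
Reagents that add atoms: tributyl(3-methylbut-2-en-1-yl)stannane, CCCC[Sn](CCCC)(CCCC)CC=C(C)C
Why: Stille cross-coupling by oxidative addition of zerovalent palladium into the ring B C–Br bond, transfer of the prenyl group from tin and reductive elimination, which with Pd(PPh3)4 is expected to give mainly the linear 3-methylbut-2-enyl isomer while ester and silyl ethers stay inert.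

Step 12
Reactants: 21 prenylated tetrasilyl ether (as named in step 11)
Product: 22 eryvarinol B, (1S,2R)-1-hydroxy-1-(4-hydroxy-2-methoxyphenyl)-3-[4-hydroxy-3-(3-methylbut-2-en-1-yl)phenyl]propan-2-yl 4-hydroxy-3,5-dimethoxybenzoate
Conditions: TBAF, AcOH (1:1), THF, 0 °C to rt
Reagents that add atoms: none
Why: Fluoride-mediated desilylation driven by Si–F bond formation, with AcOH keeping the phenols and the C1 alcohol protonated so that the C2 ester should neither migrate to the C1 oxygen nor be cleaved and the benzylic alcohol is not ionised.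

**Compound list**

1 | 3-(4-hydroxyphenyl)propanoic acid | OC(=O)CCc1ccc(O)cc1 | starting material
2 | 3-(3-bromo-4-hydroxyphenyl)propanoic acid | OC(=O)CCc1ccc(O)c(Br)c1 | intermediate
3 | tert-butyldimethylsilyl 3-[3-bromo-4-(tert-butyldimethylsilyloxy)phenyl]propanoate | CC(C)(C)[Si](C)(C)OC(=O)CCc1ccc(O[Si](C)(C)C(C)(C)C)c(Br)c1 | intermediate
4 | 3-[3-bromo-4-(tert-butyldimethylsilyloxy)phenyl]propanoic acid | OC(=O)CCc1ccc(O[Si](C)(C)C(C)(C)C)c(Br)c1 | intermediate
5 | (R)-4-benzyl-2-oxazolidinone | O=C1N[C@H](Cc2ccccc2)CO1 | starting material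
6 | 3-[3-bromo-4-(tert-butyldimethylsilyloxy)phenyl]propanoic pivalic anhydride | CC(C)(C)C(=O)OC(=O)CCc1ccc(O[Si](C)(C)C(C)(C)C)c(Br)c1 | intermediate
7 | (R)-4-benzyl-3-{3-[3-bromo-4-(tert-butyldimethylsilyloxy)phenyl]propanoyl}oxazolidin-2-one | O=C1OC[C@@H](Cc2ccccc2)N1C(=O)CCc1ccc(O[Si](C)(C)C(C)(C)C)c(Br)c1 | intermediate
8 | 4-hydroxy-2-methoxybenzaldehyde | COc1cc(O)ccc1C=O | starting material
9 | 4-(tert-butyldimethylsilyloxy)-2-methoxybenzaldehyde | COc1cc(O[Si](C)(C)C(C)(C)C)ccc1C=O | intermediate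
10 | (Z)-dibutylboron enolate of imide 7 | CCCCB(CCCC)O/C(=C\Cc1ccc(O[Si](C)(C)C(C)(C)C)c(Br)c1)N1C(=O)OC[C@H]1Cc1ccccc1 | intermediate
11 | O-dibutylboryl aldolate of 12 | COc1cc(O[Si](C)(C)C(C)(C)C)ccc1[C@H](OB(CCCC)CCCC)[C@@H](Cc1ccc(O[Si](C)(C)C(C)(C)C)c(Br)c1)C(=O)N1C(=O)OC[C@H]1Cc1ccccc1 | intermediate
12 | (R)-4-benzyl-3-{(2R,3R)-2-[3-bromo-4-(TBS-oxy)benzyl]-3-hydroxy-3-[2-methoxy-4-(TBS-oxy)phenyl]propanoyl}oxazolidin-2-one | COc1cc(O[Si](C)(C)C(C)(C)C)ccc1[C@H](O)[C@@H](Cc1ccc(O[Si](C)(C)C(C)(C)C)c(Br)c1)C(=O)N1C(=O)OC[C@H]1Cc1ccccc1 | intermediate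
13 | (2R,3R)-2-[3-bromo-4-(TBS-oxy)benzyl]-3-hydroxy-N-methoxy-3-[2-methoxy-4-(TBS-oxy)phenyl]-N-methylpropanamide | COc1cc(O[Si](C)(C)C(C)(C)C)ccc1[C@H](O)[C@@H](Cc1ccc(O[Si](C)(C)C(C)(C)C)c(Br)c1)C(=O)N(C)OC | intermediate
14 | (2R,3R)-2-[3-bromo-4-(TBS-oxy)benzyl]-N-methoxy-3-[2-methoxy-4-(TBS-oxy)phenyl]-N-methyl-3-(triethylsilyloxy)propanamide | COc1cc(O[Si](C)(C)C(C)(C)C)ccc1[C@H](O[Si](CC)(CC)CC)[C@@H](Cc1ccc(O[Si](C)(C)C(C)(C)C)c(Br)c1)C(=O)N(C)OC | intermediate
15 | 4-bromo-2,6-dimethoxyphenol | COc1cc(Br)cc(OC)c1O | starting material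
16 | (4-bromo-2,6-dimethoxyphenoxy)(tert-butyl)dimethylsilane | COc1cc(Br)cc(OC)c1O[Si](C)(C)C(C)(C)C | intermediate
17 | [4-(tert-butyldimethylsilyloxy)-3,5-dimethoxyphenyl]magnesium bromide | COc1cc([Mg]Br)cc(OC)c1O[Si](C)(C)C(C)(C)C | intermediate
18 | bromomagnesium alkoxide of the tetrahedral adduct of 17 to amide 14 | COc1cc(O[Si](C)(C)C(C)(C)C)ccc1[C@H](O[Si](CC)(CC)CC)[C@@H](Cc1ccc(O[Si](C)(C)C(C)(C)C)c(Br)c1)C(O[Mg]Br)(N(C)OC)c1cc(OC)c(O[Si](C)(C)C(C)(C)C)c(OC)c1 | intermediate
19 | (2R,3R)-2-[3-bromo-4-(TBS-oxy)benzyl]-1-[3,5-dimethoxy-4-(TBS-oxy)phenyl]-3-[2-methoxy-4-(TBS-oxy)phenyl]-3-(triethylsilyloxy)propan-1-one | COc1cc(O[Si](C)(C)C(C)(C)C)ccc1[C@H](O[Si](CC)(CC)CC)[C@@H](Cc1ccc(O[Si](C)(C)C(C)(C)C)c(Br)c1)C(=O)c1cc(OC)c(O[Si](C)(C)C(C)(C)C)c(OC)c1 | intermediate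
20 | (1S,2R)-3-[3-bromo-4-(TBS-oxy)phenyl]-1-[2-methoxy-4-(TBS-oxy)phenyl]-1-(triethylsilyloxy)propan-2-yl 3,5-dimethoxy-4-(TBS-oxy)benzoate | COc1cc(O[Si](C)(C)C(C)(C)C)ccc1[C@H](O[Si](CC)(CC)CC)[C@@H](Cc1ccc(O[Si](C)(C)C(C)(C)C)c(Br)c1)OC(=O)c1cc(OC)c(O[Si](C)(C)C(C)(C)C)c(OC)c1 | intermediate
21 | (1S,2R)-1-[2-methoxy-4-(TBS-oxy)phenyl]-3-[3-(3-methylbut-2-en-1-yl)-4-(TBS-oxy)phenyl]-1-(triethylsilyloxy)propan-2-yl 3,5-dimethoxy-4-(TBS-oxy)benzoate | COc1cc(O[Si](C)(C)C(C)(C)C)ccc1[C@H](O[Si](CC)(CC)CC)[C@@H](Cc1ccc(O[Si](C)(C)C(C)(C)C)c(CC=C(C)C)c1)OC(=O)c1cc(OC)c(O[Si](C)(C)C(C)(C)C)c(OC)c1 | intermediate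
22 | eryvarinol B | COc1cc(O)ccc1[C@H](O)[C@@H](Cc1ccc(O)c(CC=C(C)C)c1)OC(=O)c1cc(OC)c(O)c(OC)c1 | target

**Step count and risk**

Total step count: 12 steps.
Longest linear sequence: 10 steps (steps 1, 2, 3, 5, 6, 7, 9, 10, 11, 12).

Steps most likely to fail:

1. Step 10 (Baeyer–Villiger). The ring C aryl group may migrate in place of C2, whose migratory aptitude is lowered by the neighbouring C1 oxygen, or the peracid may fail to add to the hindered, conjugated carbonyl under buffered conditions. Fallback: setting out from Weinreb amide 14, MeMgBr (THF, 0 °C) should give the methyl ketone F1, in which C2 competes only with a methyl group. mCPBA/NaHCO3 should then give the C2 acetate F2 with retention, and i-Bu2AlH at −78 °C should remove the acetyl group to give the C2 alcohol F3. Yamaguchi esterification (2,4,6-trichlorobenzoyl chloride, Et3N, DMAP, toluene) with 4-(tert-butyldimethylsilyloxy)-3,5-dimethoxybenzoic acid F4, made by quenching arylmagnesium bromide 17 with CO2, should come back to the route at ester 20.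

2. Step 11 (Stille prenylation). Oxidative addition into the hindered, electron-rich ortho-silyloxy aryl bromide may be slow, and allylic transposition during transmetalation may lead to the 1,1-dimethylallyl isomer. Fallback: setting out from bromide 20, Stille coupling with allyltributylstannane (Pd(PPh3)4, toluene, 100 °C), which has no regiochemical ambiguity, should give the allyl arene F5. Cross-metathesis with 2-methyl-2-butene and second-generation Grubbs catalyst (CH2Cl2, 40 °C) should then turn the allyl into the prenyl group and come back to the route at 21.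

3. Step 9 (ketone formation). Addition of the arylmagnesium reagent to the α-branched, β-silyloxy Weinreb amide may be sluggish, or enolisation may be followed by β-elimination of the C1 silyloxy group. Fallback: setting out from 14, i-Bu2AlH (THF, −78 °C) should give the aldehyde F6, used at once, to which arylmagnesium bromide 17 should add at −78 °C to give the secondary carbinol F7 (both epimers at the new carbinol carbon serve). Oxidation with Dess–Martin periodinane and NaHCO3 in CH2Cl2 should come back to the route at ketone 19.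

**Further compounds**

F1 | step 10 | (3R,4R)-3-[3-bromo-4-(TBS-oxy)benzyl]-4-[2-methoxy-4-(TBS-oxy)phenyl]-4-(triethylsilyloxy)butan-2-one | COc1cc(O[Si](C)(C)C(C)(C)C)ccc1[C@H](O[Si](CC)(CC)CC)[C@@H](Cc1ccc(O[Si](C)(C)C(C)(C)C)c(Br)c1)C(C)=O
F2 | step 10 | (1S,2R)-3-[3-bromo-4-(TBS-oxy)phenyl]-1-[2-methoxy-4-(TBS-oxy)phenyl]-1-(triethylsilyloxy)propan-2-yl acetate | COc1cc(O[Si](C)(C)C(C)(C)C)ccc1[C@H](O[Si](CC)(CC)CC)[C@@H](Cc1ccc(O[Si](C)(C)C(C)(C)C)c(Br)c1)OC(C)=O
F3 | step 10 | (1S,2R)-3-[3-bromo-4-(TBS-oxy)phenyl]-1-[2-methoxy-4-(TBS-oxy)phenyl]-1-(triethylsilyloxy)propan-2-ol | COc1cc(O[Si](C)(C)C(C)(C)C)ccc1[C@H](O[Si](CC)(CC)CC)[C@@H](Cc1ccc(O[Si](C)(C)C(C)(C)C)c(Br)c1)O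
F4 | step 10 | 4-(tert-butyldimethylsilyloxy)-3,5-dimethoxybenzoic acid | COc1cc(C(=O)O)cc(OC)c1O[Si](C)(C)C(C)(C)C
F5 | step 11 | (1S,2R)-3-[3-allyl-4-(TBS-oxy)phenyl]-1-[2-methoxy-4-(TBS-oxy)phenyl]-1-(triethylsilyloxy)propan-2-yl 3,5-dimethoxy-4-(TBS-oxy)benzoate | COc1cc(O[Si](C)(C)C(C)(C)C)ccc1[C@H](O[Si](CC)(CC)CC)[C@@H](Cc1ccc(O[Si](C)(C)C(C)(C)C)c(CC=C)c1)OC(=O)c1cc(OC)c(O[Si](C)(C)C(C)(C)C)c(OC)c1
F6 | step 9 | (2R,3R)-2-[3-bromo-4-(TBS-oxy)benzyl]-3-[2-methoxy-4-(TBS-oxy)phenyl]-3-(triethylsilyloxy)propanal | COc1cc(O[Si](C)(C)C(C)(C)C)ccc1[C@H](O[Si](CC)(CC)CC)[C@@H](Cc1ccc(O[Si](C)(C)C(C)(C)C)c(Br)c1)C=O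
F7 | step 9 | secondary carbinol from addition of 17 to F6, epimer mixture at the new carbinol carbon, other two centres as in 19 | COc1cc(O[Si](C)(C)C(C)(C)C)ccc1[C@H](O[Si](CC)(CC)CC)[C@@H](Cc1ccc(O[Si](C)(C)C(C)(C)C)c(Br)c1)C(O)c1cc(OC)c(O[Si](C)(C)C(C)(C)C)c(OC)c1
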